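The data are calculated from invented constants; the scatter is artificial.

1. If the complex with one exchanged is treated as a tank, fed from the starting complex at a = k_in[incoming ligand] and drained at b = k_on[incoming ligand] + k_d (onward exchange plus decomposition), its level is a/(b−a)·(e^(−at) − e^(−bt)). This is the pseudo-first-order view. At its peak, feed equals drain.

in all of them: starting complex 0.25 M
- oak: incoming ligand 0.15 M; run made earlier
- larch: incoming ligand 1.3 M; run made earlier
- Thursday's: incoming ligand 0.125 M; time 4.0 min
- Saturday's: incoming ligand 0.750 M; time 4.0 min
- Sunday's: incoming ligand 1.00 M; time 4.0 min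

| run | time / min | complex with one exchanged / % | complex with two exchanged / % |
|---|---|---|---|
| oak | 0.500 | 1.7 | 0.6 |
| oak | 1.00 | 5.9 | 0 |
| oak | 1.50 | 4.2 | 1.1 |
| oak | 2.50 | 8.1 | 1.6 |
| oak | 3.00 | 6.7 | 1.6 |
| larch | 0.250 | 10.4 | 1.2 |
| larch | 0.667 | 20.2 | 8.4 |
| larch | 1.33 | 21.0 | 16.4 |
| larch | 2.00 | 17.9 | 21.9 |
| larch | 3.00 | 15.2 | 27.8 |

(readings scatter by 1 percentage point)

- amount of complex with one exchanged at the end, in percent of the starting complex charged, for each flask in turn (Thursday's, Saturday's, Sunday's)

2. Larch's first readings of the complexes with one and two exchanged, added and taken by logarithm, give k_in = 0.379 /M/min.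

3. Larch's highest reading of the complex with one exchanged, 21.0 % at 1.33 min, is taken as the peak. Setting feed equal to drain there gives b = 1.22 /min.

4. Oak's last two readings average 7.40 % at 2.75 min, and with a = 0.0569 /min the same rule gives b = 0.658 /min. Objection: oak's tank may still be filling. Its fill factor, one minus e^(−(b−a)t), is 0.808, which corrects b to 0.588 /min. The two runs then give k_on = 0.548 /M/min and k_d = 0.506 /min.

5. Saturday's peak time, the moment at which the tank's level tops out, ln(b/a)/(b−a) reckoned at the charged [incoming ligand], is 1.85 min, earlier than the end. Thursday's is 4.73 min, later than the end, and Sunday's is 1.51 min.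

6. Objection: the incoming ligand is consumed. Taking off half of what the first exchange uses gives a mean [incoming ligand] of 0.103 M, 0.665 M and 0.902 M in Thursday's, Saturday's and Sunday's flasks. With these means, this reckoning gives 5.61 %, 13.6 % and 12.3 % of the complex with one exchanged at the end.

7. The forecast stands higher than this reckoning, at 6.5 %, 14.5 % and 13.5 %. Its B is the complex with one exchanged: “Larch's late B runs above the model, so I nudged the higher values upward.”

8. The flasks give 6.72 %, 16.0 % and 15.6 %, within the forecast's tolerance.

    complex with two exchanged + incoming ligand ⇌ leaving ligand + complex with three exchanged (K = 0.730, k = 0.230 /M/min)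
    complex with one exchanged → decomposed reagent (k = 0.330 /min)
    complex with one exchanged + incoming ligand ⇌ leaving ligand + complex with two exchanged (K = 1.10, k = 0.770 /M/min)
    starting complex + incoming ligand ⇌ leaving ligand + complex with one exchanged (K = 2.60, k = 0.380 /M/min)

At 4.00 min, Thursday's flask still makes the complex with one exchanged 1.04 times faster than it uses it up, each step taken net, and Thursday's reckoned peak time of 4.73 min lies beyond that moment. Saturday's reckoned peak time of 1.85 min lies before 2.00 min, and Saturday's flask holds 18.1 % of the complex with one exchanged at that time and 16.0 % at 4.00 min.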